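## Structural features

The target 21 is an open-chain bis(bibenzyl) of four benzene rings. Ring A (3-hydroxyphenyl) is joined by a CH2CH2 bridge to ring B (1,4-phenylene), ring B is joined through a diaryl ether oxygen to ring C, and ring C is joined by a second CH2CH2 bridge to ring D (2,3-dihydroxyphenyl). Ring C is 1,2,4-trisubstituted: C1 carries OH, C2 the ether oxygen to ring B and C4 the bridge to ring D, while C3, C5 and C6 carry hydrogen. The molecule has no stereocentre; the two sp3 centres that appear in ring C during the synthesis are 1,3-related, not adjacent, and vanish again. The fragile groups are the four phenols, above all the catechol of ring D and the 2-aryloxyphenol of ring C, which oxidise easily to quinones once free and are therefore kept as methyl ethers until the last step. The benzylic CH2 groups are mildly oxidisable, and the diaryl ether must survive the deprotection. The real difficulty is the unsymmetrical oxygenation of ring C combined with a C–O–C link between two electron-rich, unactivated rings, which would normally require a metal-mediated aryl C–O coupling next to an ortho oxygen substituent. The key step exploits the fact that C1 (OH) of ring C is para to C4 (chain) and ortho to C2 (OAr), the pattern of a 4-alkylcyclohexanone oxygenated at its α-carbon. C6–C1–C2 can thus come from an aryloxyacetone, C4–C5 from the α- and carbonyl carbons of an aldehyde and C3 from formaldehyde, with the ether oxygen attached while C2 is still sp3.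

## Logic of the disconnections

21 to 20: the three O–CH3 bonds on rings A and D are restored. The free catechol and phenols could not be carried through base, oxidant and palladium, whereas methyl ethers can. The gain is that only the ring C hydroxyl remains free. The forward step must cleave three alkyl–oxygen bonds without touching the aryl–O–aryl link, which has no sp3 carbon to be attacked.

20 to 18: ring C is taken down one oxidation level by returning two hydrogens to C2 and C3 and writing the phenol in its keto form, which leads through 19 to 18. The reason is that a cyclohexenone can be assembled by carbonyl chemistry, and the diaryl ether becomes an alkyl aryl ether α to a ketone. The forward step must dehydrogenate the ring and leave the four benzylic CH2 groups alone. The two stereocentres of 18 need no control because both carbons become trigonal.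

18 to 13, 14 and 7: three C–C bonds of ring C are cut, C3–C4, C2–C3 and C5–C6 (ring C numbering of 21). This divides the ring into a three-carbon ketone unit, a two-carbon aldehyde unit and a one-carbon unit, and it separates the ring A–B half from the ring D half, so the synthesis becomes convergent. The forward step must form 15 first, then achieve conjugate addition in preference to 1,2-addition (via 16), and then close the six-membered ring by aldol condensation (via 17). Which α-carbon of 7 reacts first does not matter.

7 to 5 and 6: the O–CH2 bond is cut. This turns the diaryl ether problem into a phenol O-alkylation with a reactive α-halo ketone. The forward step needs only a mild base and no metal.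

5 to 4, then to 1 and 2: the benzyl–oxygen bond and the two hydrogens of the A–B bridge are restored (4), and the bridge C=C bond is cut into an aldehyde and a benzylic phosphonium salt. Both aromatic rings are then purchasable with their oxygen in place. The forward olefination needs no geometric control, and one hydrogenation must both saturate the alkene and free the phenol.

13 to 12, 11, then 8 and 9: the aldehyde is traced to the primary alcohol 12, 12 to the alkene 11, and the C=C bond next to ring D is cut. Ring D then comes from a cheap benzaldehyde with both oxygens already in the 2,3-positions, and the three-carbon unit arrives with its oxygen. The forward olefination must tolerate a free hydroxyl on the ylide (via 10), and the final oxidation must stop at the aldehyde.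

## Other disconnections considered

Alternative 1: Ring B is cut at the two ring bonds that connect its C(OAr)–CH unit to the other four ring carbons, which leads to methyl coumalate A1 and the aryl ethynyl ether A2 (ring C with O–C≡CH at C2, OMe at C1 and the ring D bridge at C4). In the forward direction the electron-poor pyranone A1 and the electron-rich alkyne A2 would undergo a [4+2] cycloaddition, and loss of CO2 from the bridged lactone would leave the methyl 4-aryloxybenzoate A3.
- In its favour: the polarisation of both partners (nucleophilic terminal alkyne carbon to C6 of A1) fixes the para relation of ester and aryloxy group. The ring is aromatic as soon as CO2 leaves, so no dehydrogenation is needed; on this point it is better than the chosen plan. Like the chosen plan it needs no metal-mediated aryl C–O coupling.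
- Against it: ring B is the least demanding ring of the target, a para-disubstituted benzene obtainable with both positions functionalised. A2 needs the ether oxygen on an sp carbon and has to be made through a dihalovinyl ether and strong base; it is far less robust than 7. An aryloxyalkyne is a weaker donor than an alkoxy- or aminoalkyne, so the cycloaddition would need heat at which A2 may oligomerise. The ester of A3 must still be reduced to the aldehyde, joined to 2 by Wittig reaction and hydrogenated, and four methyl ethers would then have to be cleaved.
- Comparison: on structure, it builds the ring whose substitution is trivial, whereas the chosen plan builds ring C, whose 1,2,4-pattern is the actual problem. On mechanism, the pericyclic key step has an intrinsic regiochemical bias and is the equal of the chosen plan, which is indifferent to regiochemistry. On step economy, about ten to eleven steps in a nearly linear order compare badly with nine steps and a longest line of six.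

Alternative 2: The bond between ring D and the benzylic carbon of the C–D bridge is cut, with ring D traced to 2-iodo-6-methoxyphenol A4 and the rest to the arylacetylene A5. In the forward direction Sonogashira coupling with PdCl2(PPh3)2, CuI and Et3N and 5-endo-dig attack of the phenolic oxygen in the same flask would give the 2-arylbenzofuran A6. Hydrogenation of the furan C=C bond and hydrogenolysis of the benzylic C–O bond would then open the heterocycle to the bibenzyl phenol A7, which is demethylated.
- In its favour: the coupling–cyclisation is among the most dependable C–C bond formations, and the ortho oxygen of ring D serves first as a handle and is then kept. On reliability of the key step it is better than the chosen plan. In step count it is about equal: A5 can be reached from 5 by an aryl C–O coupling and an aldehyde-to-alkyne homologation, for roughly eight to nine steps in all.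
- Against it: the furan ring is not part of the target, so a C–O bond is made only to be broken. The reductive opening is delicate: hydrogenolysis of a 2-aryl-2,3-dihydrobenzofuran needs acidic or forcing conditions, and dissolving-metal variants would also cleave the diaryl ether. A5 already contains the diaryl ether, which must come from a CuI-mediated Ullmann coupling of two electron-rich partners, the step the chosen plan avoids. The key step forms one skeletal bond and none of the four benzene rings.
- Comparison: on structure, it solves the easy C–D bridge and leaves ring C and the ether to conventional coupling. On mechanism, it has the safer key step but the riskier unmasking, the reverse of the chosen plan; both carry a temporary feature (a furan ring there, a partly saturated ring here) and are equal in that. On step economy, the count is similar but the longest line is longer and the route less convergent.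

Alternative 3: Ring A is cut at C2–C3 and C5–C6 (C1 bears OH, C3 the bridge), which leads to ethyl acetoacetate A8 and the 5-arylpent-2-enal A9 that carries rings B, C and D. In the forward direction Michael addition of A8 to A9 and intramolecular aldol condensation would give the cyclohexenone ester A10. Ester hydrolysis with decarboxylation, dehydrogenation and demethylation would finish ring A.
- In its favour: a β-keto ester is a much better Michael donor than the singly activated ketone 7, and the reaction class is established under base and under secondary-amine catalysis. On donor acidity and precedent it is better than the chosen plan. The meta relation of OH and chain follows directly from the connectivity.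
- Against it: ring A is a plain 3-oxygenated phenyl group that 2 supplies ready-made. A9 would be the most elaborate intermediate of the synthesis and needs the diaryl ether (aryl C–O coupling), the C–D bridge and a homologation to the enal before the annulation can be tried. A β-substituted enal is a slower acceptor, and Knoevenagel condensation at the aldehyde competes. The ester must be removed in an extra step.
- Comparison: on structure, the annulation is spent on the simplest ring. On mechanism, the logic is the same as in the chosen plan (Michael addition, aldol closure, late aromatisation, transient stereocentres of no consequence), so the two are equal there, and the alternative is better in enolate generation. On step economy, three operations follow the annulation instead of two and the longest linear sequence precedes it, so the total would lie well above nine.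

Key step: step 7

Assumption: 1, 2, 6, 8, 9 and 14 (as 37% aqueous solution) are taken as purchasable. The target is achiral, so no configuration has to be set; the benzyl ether in 1 keeps the aldehyde electrophilic in the olefination and is removed by the hydrogenation of step 2.

## Steps

Step 1
Reactants: 1 4-(benzyloxy)benzaldehyde; 2 (3-methoxybenzyl)triphenylphosphonium chloride
Product: 4 1-(benzyloxy)-4-[2-(3-methoxyphenyl)ethenyl]benzene (E/Z mixture), via phosphorus ylide 3 (not isolated)
Conditions: KOtBu, THF, 0 °C to rt
Reagents that add atoms: none
Why: Wittig olefination with a semi-stabilised benzylic ylide; the alkene geometry is irrelevant because step 2 saturates it, and the O-benzyl group avoids a deactivating phenoxide on the aldehyde.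

Step 2
Reactants: 4 1-(benzyloxy)-4-[2-(3-methoxyphenyl)ethenyl]benzene
Product: 5 4-[2-(3-methoxyphenyl)ethyl]phenol
Conditions: H2 (1 atm), 10% Pd/C, EtOAc/EtOH, rt
Reagents that add atoms: none
Why: Catalytic hydrogenation should saturate the stilbene double bond and hydrogenolyse the benzyl ether in the same operation; the aryl methyl ether is inert.

Step 3
Reactants: 5 4-[2-(3-methoxyphenyl)ethyl]phenol; 6 chloroacetone
Product: 7 1-{4-[2-(3-methoxyphenyl)ethyl]phenoxy}propan-2-one
Conditions: K2CO3, acetone, reflux
Reagents that add atoms: none
Why: Williamson ether synthesis; the phenoxide displaces chloride from the activated α-halo ketone by SN2, which installs the future diaryl ether oxygen without any aryl C–O coupling.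

Step 4
Reactants: 8 2,3-dimethoxybenzaldehyde; 9 (3-hydroxypropyl)triphenylphosphonium bromide
Product: 11 4-(2,3-dimethoxyphenyl)but-3-en-1-ol (E/Z mixture), via oxido ylide 10 (not isolated)
Conditions: 9, n-BuLi (2.1 equiv), THF, −20 °C to 0 °C; then 8, 0 °C to rt; H2O
Reagents that add atoms: none
Why: Wittig olefination with a γ-oxido ylide; two equivalents of base deprotonate the hydroxyl and the α-carbon, and the alkene geometry is of no account because step 5 saturates it.

Step 5
Reactants: 11 4-(2,3-dimethoxyphenyl)but-3-en-1-ol
Product: 12 4-(2,3-dimethoxyphenyl)butan-1-ol
Conditions: H2 (1 atm), 10% Pd/C, EtOAc, rt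
Reagents that add atoms: none
Why: Catalytic hydrogenation of a styrene-type double bond; the homoallylic C–O bond is not prone to hydrogenolysis.

Step 6
Reactants: 12 4-(2,3-dimethoxyphenyl)butan-1-ol
Product: 13 4-(2,3-dimethoxyphenyl)butanal
Conditions: TEMPO (10 mol %), PhI(OAc)2 (1.1 equiv), CH2Cl2, rt
Reagents that add atoms: none
Why: Oxoammonium-mediated oxidation of a primary alcohol stops at the aldehyde in the absence of water and leaves the dimethoxyarene alone; the aldehyde is used promptly in step 7.

Step 7
Reactants: 13 4-(2,3-dimethoxyphenyl)butanal; 14 formaldehyde; 7 1-{4-[2-(3-methoxyphenyl)ethyl]phenoxy}propan-2-one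
Product: 18 4-[2-(2,3-dimethoxyphenyl)ethyl]-6-{4-[2-(3-methoxyphenyl)ethyl]phenoxy}cyclohex-2-en-1-one (mixture of diastereomers), via 2-methylidene aldehyde 15 (not isolated), via keto aldehyde 16 (not isolated), via ketol 17 (not isolated)
Conditions: 13, 14 (37% aq., 1.0 equiv), pyrrolidine (10 mol %), EtCO2H (10 mol %), i-PrOH, 45 °C; then 7 (1.1 equiv), K2CO3 (0.5 equiv), MeOH, 0 °C to 50 °C
Reagents that add atoms: none
Why: Proposed new method: the closest known reaction types are the amine/acid-catalysed α-methylenation of aliphatic aldehydes with formalin and the Robinson annulation of ketones with α-substituted acroleins, and what is untested is their union in one flask with an α-aryloxy methyl ketone as donor. Pyrrolidinium propanoate should convert 13 through its enamine into the Mannich adduct with 14 and eliminate the amine to give 15 (bond C3–C4 of ring C); since 14 is used in one equivalent and consumed before 7 is added, 7 meets no free formaldehyde. K2CO3 in MeOH then generates the enolate of 7, preferentially at the more acidic oxygen-substituted carbon, and conjugate addition to the unsubstituted methylene terminus of 15 forms C2–C3 and gives 16; 1,2-addition to the aldehyde is reversible and drains back, whereas the 1,4-adduct is carried forward. The methyl-side enolate of 16 should close onto the aldehyde by a 6-(enolendo)-exo-trig aldol addition to 17 (bond C5–C6), the only closure that gives an unstrained ring, and E1cB loss of water delivers 18. The two stereocentres of 18 (C4 and C6 of the enone) arise without control and need none, because step 8 makes both carbons trigonal. The selectivity required is 1,4- over 1,2-addition and annulation over oligomerisation of 15, which the unhindered β-carbon of 15, the slight excess of 7 and the low starting temperature should secure. Which α-carbon of 7 reacts first is immaterial, since either order of bond formation places the chain para and the aryloxy group ortho to the carbonyl and leads to 20 after step 8.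

Step 8
Reactants: 18 4-[2-(2,3-dimethoxyphenyl)ethyl]-6-{4-[2-(3-methoxyphenyl)ethyl]phenoxy}cyclohex-2-en-1-one
Product: 20 4-[2-(2,3-dimethoxyphenyl)ethyl]-2-{4-[2-(3-methoxyphenyl)ethyl]phenoxy}phenol, via dienone tautomer 19 (not isolated)
Conditions: Pd(OCOCF3)2 (5 mol %), 2-(dimethylamino)pyridine (10 mol %), TsOH (20 mol %), O2 (1 atm), DMSO, 80 °C
Reagents that add atoms: none
Why: Aerobic dehydrogenation of a cyclohexenone to a phenol catalysed by divalent palladium: a carbon-bound palladium enolate at C6 undergoes β-hydride elimination to 19, which tautomerises to the phenol, and O2 reoxidises zerovalent palladium. Both stereocentres are erased here.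

Step 9
Reactants: 20 4-[2-(2,3-dimethoxyphenyl)ethyl]-2-{4-[2-(3-methoxyphenyl)ethyl]phenoxy}phenol
Product: 21 3-[2-(4-hydroxy-3-{4-[2-(3-hydroxyphenyl)ethyl]phenoxy}phenyl)ethyl]benzene-1,2-diol
Conditions: BBr3 (6 equiv), CH2Cl2, −78 °C to rt; then H2O, under argon
Reagents that add atoms: none
Why: Lewis-acid cleavage of aryl methyl ethers: boron coordinates each methoxy oxygen and bromide attacks the methyl carbon by SN2. The diaryl ether offers no sp3 carbon and should remain intact.

## Compound list

1 | 4-(benzyloxy)benzaldehyde | O=Cc1ccc(OCc2ccccc2)cc1 | starting material
2 | (3-methoxybenzyl)triphenylphosphonium chloride | COc1cccc(C[P+](c2ccccc2)(c2ccccc2)c2ccccc2)c1.[Cl-] | starting material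
3 | (3-methoxybenzylidene)triphenylphosphorane | COc1cccc(C=P(c2ccccc2)(c2ccccc2)c2ccccc2)c1 | intermediate
4 | 1-(benzyloxy)-4-[2-(3-methoxyphenyl)ethenyl]benzene (E/Z mixture) | COc1cccc(C=Cc2ccc(OCc3ccccc3)cc2)c1 | intermediate
5 | 4-[2-(3-methoxyphenyl)ethyl]phenol | COc1cccc(CCc2ccc(O)cc2)c1 | intermediate
6 | chloroacetone (1-chloropropan-2-one) | CC(=O)CCl | starting material
7 | 1-{4-[2-(3-methoxyphenyl)ethyl]phenoxy}propan-2-one | CC(=O)COc1ccc(CCc2cccc(OC)c2)cc1 | intermediate
8 | 2,3-dimethoxybenzaldehyde | COc1cccc(C=O)c1OC | starting material
9 | (3-hydroxypropyl)triphenylphosphonium bromide | OCCC[P+](c1ccccc1)(c1ccccc1)c1ccccc1.[Br-] | starting material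
10 | lithium 3-(triphenyl-λ5-phosphanylidene)propan-1-olate | [Li+].[O-]CCC=P(c1ccccc1)(c1ccccc1)c1ccccc1 | intermediate
11 | 4-(2,3-dimethoxyphenyl)but-3-en-1-ol (E/Z mixture) | COc1cccc(C=CCCO)c1OC | intermediate
12 | 4-(2,3-dimethoxyphenyl)butan-1-ol | COc1cccc(CCCCO)c1OC | intermediate
13 | 4-(2,3-dimethoxyphenyl)butanal | COc1cccc(CCCC=O)c1OC | intermediate
14 | formaldehyde | C=O | starting material
15 | 4-(2,3-dimethoxyphenyl)-2-methylidenebutanal | C=C(CCc1cccc(OC)c1OC)C=O | intermediate
16 | 2-[2-(2,3-dimethoxyphenyl)ethyl]-4-{4-[2-(3-methoxyphenyl)ethyl]phenoxy}-5-oxohexanal (diastereomer mixture) | O=CC(CCc1cccc(OC)c1OC)CC(Oc1ccc(CCc2cccc(OC)c2)cc1)C(C)=O | intermediate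
17 | 4-[2-(2,3-dimethoxyphenyl)ethyl]-3-hydroxy-6-{4-[2-(3-methoxyphenyl)ethyl]phenoxy}cyclohexan-1-one (diastereomer mixture) | O=C1CC(O)C(CCc2cccc(OC)c2OC)CC1Oc1ccc(CCc2cccc(OC)c2)cc1 | intermediate
18 | 4-[2-(2,3-dimethoxyphenyl)ethyl]-6-{4-[2-(3-methoxyphenyl)ethyl]phenoxy}cyclohex-2-en-1-one (diastereomer mixture) | O=C1C=CC(CCc2cccc(OC)c2OC)CC1Oc1ccc(CCc2cccc(OC)c2)cc1 | intermediate
19 | 4-[2-(2,3-dimethoxyphenyl)ethyl]-2-{4-[2-(3-methoxyphenyl)ethyl]phenoxy}cyclohexa-2,5-dien-1-one | O=C1C=CC(CCc2cccc(OC)c2OC)C=C1Oc1ccc(CCc2cccc(OC)c2)cc1 | intermediate
20 | 4-[2-(2,3-dimethoxyphenyl)ethyl]-2-{4-[2-(3-methoxyphenyl)ethyl]phenoxy}phenol | COc1cccc(CCc2ccc(Oc3cc(CCc4cccc(OC)c4OC)ccc3O)cc2)c1 | intermediate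
21 | 3-[2-(4-hydroxy-3-{4-[2-(3-hydroxyphenyl)ethyl]phenoxy}phenyl)ethyl]benzene-1,2-diol (CNP0185459.0) | Oc1cccc(CCc2ccc(Oc3cc(CCc4cccc(O)c4O)ccc3O)cc2)c1 | target

## Step count and least certain steps

Total: 9 steps. Longest linear sequence: 6 steps (steps 1–3 or steps 4–6, then steps 7–9).

Step 7 (key step, proposed new method). The most likely failure is oligomerisation of the 2-methylidene aldehyde, or 1,2-addition and crossed-aldol pathways consuming the partners before conjugate addition, because carbonate produces only a low concentration of the enolate of a singly activated ketone; a second conjugate addition at the still acidic aryloxy-bearing carbon is a further drain. The fallback uses known chemistry in separate operations and sets out from 13 and 7. The α-methylenation is run alone (pyrrolidine, EtCO2H, 37% aq. formaldehyde, i-PrOH, 45 °C) and 15 is isolated. Ketone 7 is condensed with pyrrolidine (toluene, reflux, water separator) to the enamine 1-(1-{4-[2-(3-methoxyphenyl)ethyl]phenoxy}prop-1-en-2-yl)pyrrolidine F1. Stork enamine Michael addition of F1 to 15 (dioxane, rt to 60 °C) and hydrolysis with aqueous AcOH/NaOAc should give 16, which is cyclised and dehydrated with KOH in MeOH to 18, where the route resumes.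

Step 8. The dehydrogenation may stall because palladation at the α-carbon that carries the aryloxy group is slow, or the electron-rich phenol formed may be oxidised further under O2. The fallback sets out from 18 and replaces C–H palladation by halogenation–elimination: I2 (20 mol %) in DMSO at 100 °C should iodinate the enol at C6 to give 4-[2-(2,3-dimethoxyphenyl)ethyl]-6-iodo-6-{4-[2-(3-methoxyphenyl)ethyl]phenoxy}cyclohex-2-en-1-one F2, which loses HI to 19 and tautomerises to 20, where the route resumes; DMSO reoxidises the iodide.

Step 4. Generation of the doubly deprotonated ylide may be incomplete, or its aggregation may leave the ortho-substituted aldehyde unconverted. The fallback sets out from 8 and carries the aldehyde carbon masked as an acetal instead of as an alcohol. Commercial [2-(1,3-dioxolan-2-yl)ethyl]triphenylphosphonium bromide with KOtBu in THF gives [2-(1,3-dioxolan-2-yl)ethylidene]triphenylphosphorane F3, which with 8 should give 2-[3-(2,3-dimethoxyphenyl)prop-2-en-1-yl]-1,3-dioxolane F4. Hydrogenation (H2, 10% Pd/C, EtOAc) gives 2-[3-(2,3-dimethoxyphenyl)propyl]-1,3-dioxolane F5, and mild hydrolysis (AcOH/H2O, 50 °C) returns to the route at 13, so steps 5 and 6 are not needed.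

Step 9. Cleavage at the vicinal dimethoxy unit may be incomplete, or the liberated catechol may oxidise in air during work-up. The fallback sets out from 20 and replaces the Lewis acid by a Brønsted-acid/chloride demethylation in molten pyridinium chloride (about 190 °C, argon), which leads directly to 21 and makes no new compound on the way (entry F0).

## Further compounds

F1 | step 7 | 1-(1-{4-[2-(3-methoxyphenyl)ethyl]phenoxy}prop-1-en-2-yl)pyrrolidine (double-bond isomers) | CC(=COc1ccc(CCc2cccc(OC)c2)cc1)N1CCCC1
F2 | step 8 | 4-[2-(2,3-dimethoxyphenyl)ethyl]-6-iodo-6-{4-[2-(3-methoxyphenyl)ethyl]phenoxy}cyclohex-2-en-1-one | O=C1C=CC(CCc2cccc(OC)c2OC)CC1(I)Oc1ccc(CCc2cccc(OC)c2)cc1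
F3 | step 4 | [2-(1,3-dioxolan-2-yl)ethylidene]triphenylphosphorane | C(CC1OCCO1)=P(c1ccccc1)(c1ccccc1)c1ccccc1
F4 | step 4 | 2-[3-(2,3-dimethoxyphenyl)prop-2-en-1-yl]-1,3-dioxolane (E/Z mixture) | COc1cccc(C=CCC2OCCO2)c1OC
F5 | step 4 | 2-[3-(2,3-dimethoxyphenyl)propyl]-1,3-dioxolane | COc1cccc(CCCC2OCCO2)c1OC
F0 | step 9 | none | none
A1 | alternative 1 | methyl coumalate (methyl 2-oxo-2H-pyran-5-carboxylate) | COC(=O)C1=COC(=O)C=C1
A2 | alternative 1 | 4-[2-(2,3-dimethoxyphenyl)ethyl]-2-(ethynyloxy)-1-methoxybenzene | C#COc1cc(CCc2cccc(OC)c2OC)ccc1OC
A3 | alternative 1 | methyl 4-{5-[2-(2,3-dimethoxyphenyl)ethyl]-2-methoxyphenoxy}benzoate | COC(=O)c1ccc(Oc2cc(CCc3cccc(OC)c3OC)ccc2OC)cc1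
A4 | alternative 2 | 2-iodo-6-methoxyphenol | COc1cccc(I)c1O
A5 | alternative 2 | 4-ethynyl-1-methoxy-2-{4-[2-(3-methoxyphenyl)ethyl]phenoxy}benzene | C#Cc1ccc(OC)c(Oc2ccc(CCc3cccc(OC)c3)cc2)c1
A6 | alternative 2 | 7-methoxy-2-(4-methoxy-3-{4-[2-(3-methoxyphenyl)ethyl]phenoxy}phenyl)-1-benzofuran | COc1cccc2cc(-c3ccc(OC)c(Oc4ccc(CCc5cccc(OC)c5)cc4)c3)oc12
A7 | alternative 2 | 2-methoxy-6-[2-(4-methoxy-3-{4-[2-(3-methoxyphenyl)ethyl]phenoxy}phenyl)ethyl]phenol | COc1cccc(CCc2ccc(OC)c(Oc3ccc(CCc4cccc(OC)c4)cc3)c2)c1O
A8 | alternative 3 | ethyl acetoacetate | CCOC(=O)CC(C)=O
A9 | alternative 3 | (E)-5-(4-{5-[2-(2,3-dimethoxyphenyl)ethyl]-2-methoxyphenoxy}phenyl)pent-2-enal | O=C/C=C/CCc1ccc(Oc2cc(CCc3cccc(OC)c3OC)ccc2OC)cc1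
A10 | alternative 3 | ethyl 6-[2-(4-{5-[2-(2,3-dimethoxyphenyl)ethyl]-2-methoxyphenoxy}phenyl)ethyl]-2-oxocyclohex-3-ene-1-carboxylate (diastereomer mixture) | CCOC(=O)C1C(=O)C=CCC1CCc1ccc(Oc2cc(CCc3cccc(OC)c3OC)ccc2OC)cc1
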